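**Strategy (ent-kaurane numbering).** Ring C (C8, C9, C11, C12, C13, C14) is opened across C8–C14 and C12–C13. C8 is α to the C7 lactone carbonyl and C13 can carry C16 as an acyl group, so both bonds are made in one flask by an anionic [4+2] annulation. The lithium enolate of spirolactone iodide 16, whose C9 already bears the C11–C12 iodoethyl arm, adds to S-ethyl thioacrylate (C14=C13–C16), and the new thioester enolate closes ring C by intramolecular alkylation. C8 and C13 stay epimerisable, so the mixture funnels to the diastereomer (C16 trans to C10) needed for the later palladium-mediated closure of ring D.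

Key step: step 10

Numbering used below: ring A = C1–C5 and C10; lactone = C7(=O)–O–C20–C10–C9–C8; C6 = aldehyde carbon; ring D = C8, C14, C13, C16, C15; C17 = exocyclic methylene carbon.

Assumption: 4,4-dimethylcyclohexa-2,5-dien-1-one and S-ethyl thioacrylate are taken as purchasable; each is otherwise one routine step from 4,4-dimethylcyclohex-2-en-1-one, or from acryloyl chloride and ethanethiol.

**Step 1**
Reactants: 1 4,4-dimethylcyclohexa-2,5-dien-1-one
Product: 2 (5R)-5-ethenyl-4,4-dimethylcyclohex-2-en-1-one
Conditions: CH2=CHBF3K, [Rh(cod)2]BF4 (3 mol %), (R)-BINAP, toluene/H2O, 100 °C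
Reagents that add atoms: potassium vinyltrifluoroborate, C=C[B-](F)(F)F.[K+]
Why: Rhodium-catalysed asymmetric 1,4-addition (Hayashi–Miyaura reaction) desymmetrises the prochiral dienone, the BINAP enantiomer (chosen by analogy with additions to 2-cyclohexenone) fixing C5 as R and leaving the second enone as the C1/C2=C3 unit of the target.

**Step 2**
Reactants: 2 (5R)-5-ethenyl-4,4-dimethylcyclohex-2-en-1-one
Product: 3 (5S)-6-[(benzyloxy)methyl]-5-ethenyl-4,4-dimethylcyclohex-2-en-1-one (5,6-trans drawn)
Conditions: LiN(iPr)2, THF, −78 °C; BnOCH2Cl, −78 to −20 °C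
Reagents that add atoms: benzyl chloromethyl ether, ClCOCc1ccccc1
Why: Kinetic enolate alkylation at the only enolisable position (C10) installs C20 as its benzyl ether; the new centre is planarised again in step 3, so its configuration does not matter.

**Step 3**
Reactants: 3 (5S)-6-[(benzyloxy)methyl]-5-ethenyl-4,4-dimethylcyclohex-2-en-1-one
Product: 4 keto ester with quaternary C10 (propanoate chain trans and CH2OBn cis to the ethenyl group)
Conditions: LiN(iPr)2, THF, −78 °C; methyl acrylate, −78 °C; AcOH
Reagents that add atoms: methyl acrylate, C=CC(=O)OC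
Why: Michael addition of the tetrasubstituted lithium enolate creates the quaternary C10, the acceptor approaching anti to the C5 ethenyl group so that C9 ends trans and C20 cis to the future C6.

**Step 4**
Reactants: 4 keto ester with quaternary C10
Product: 6 spirolactone enone, via hydroxy ester 5 (not isolated)
Conditions: BCl3, CH2Cl2, −78 °C; MeOH; then TsOH (cat.), CH2Cl2, rt
Reagents that add atoms: none
Why: Lewis-acid cleavage of the benzyl ether spares both alkenes, and the freed C20 hydroxyl closes the six-membered lactone onto the methyl ester by acid-catalysed lactonisation.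

**Step 5**
Reactants: 6 spirolactone enone
Product: 8 spirolactone diol (C1–OH cis to C20), via ozonide 7 (not isolated)
Conditions: O3, CH2Cl2, −78 °C; then MeOH, CeCl3·7H2O, NaBH4, −78 to 0 °C
Reagents that add atoms: ozone, [O-][O+]=O
Why: Ozonolysis takes the electron-rich ethenyl group in preference to the conjugated C2=C3 bond, and the reductive work-up under Luche conditions gives the C6 alcohol and reduces the C1 ketone 1,2 with hydride arriving anti to the axial C20; the C1 configuration is inconsequential because C1 is re-oxidised in step 19.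

**Step 6**
Reactants: 8 spirolactone diol
Product: 9 bis-silyl ether (C1–OTBS, C6–OTBS)
Conditions: TBSOTf, 2,6-lutidine, CH2Cl2, −78 to 0 °C
Reagents that add atoms: tert-butyldimethylsilyl triflate, CC(C)(C)[Si](C)(C)OS(=O)(=O)C(F)(F)F
Why: Silyl triflate silylation protects the primary and the hindered allylic secondary alcohol in one operation as ethers that survive the enolate, organometallic and oxidation steps ahead.

**Step 7**
Reactants: 9 bis-silyl ether
Product: 12 unsaturated spirolactone (C8=C9), via selenide 10 (not isolated), via selenoxide 11 (not isolated)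
Conditions: LiN(iPr)2, THF, −78 °C; PhSeBr; then H2O2, pyridine, CH2Cl2, 0 °C to rt
Reagents that add atoms: phenylselenenyl bromide, Br[Se]c1ccccc1 (retained in 10 and 11 only); hydrogen peroxide, OO (oxygen retained in 11 only)
Why: α-Selenenylation of the lactone enolate (C8 is the only acidic position) and syn-elimination of the selenoxide (selenoxide elimination) introduce the C8=C9 double bond.

**Step 8**
Reactants: 12 unsaturated spirolactone
Product: 14 9-ethenyl spirolactone, via silyl ketene acetal 13 (not isolated)
Conditions: CH2=CHMgBr, CuBr·SMe2 (20 mol %), Me3SiCl, THF, −78 to −40 °C; aq NH4Cl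
Reagents that add atoms: vinylmagnesium bromide, C=C[Mg]Br; chlorotrimethylsilane, C[Si](C)(C)Cl (retained in 13 only)
Why: Copper-catalysed, Me3SiCl-accelerated conjugate addition delivers C11–C12 to C9 on the lactone face anti to C5 (the spiro neighbour that carries the CH2OTBS arm and adjoins the gem-dimethyl carbon), which sets C9 with C11 on the C1 side as required.

**Step 9**
Reactants: 14 9-ethenyl spirolactone
Product: 16 iodide (C9–CH2CH2I), via alkylzirconocene chloride 15 (not isolated)
Conditions: Cp2Zr(H)Cl, THF, rt; then I2, 0 °C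
Reagents that add atoms: iodine, II; zirconocene chloride hydride, [H][Zr](Cl)(C1C=CC=C1)C1C=CC=C1 (retained in 15 only)
Why: Hydrozirconation places the metal at the terminal carbon of the monosubstituted alkene (the hindered ring A alkene should not react) and iodinolysis of the C–Zr bond gives the primary iodide at C12.

**Step 10**
Reactants: 16 iodide
Product: 18 bicyclic thioester lactone (ring C closed), via thioester enolate 17 (not isolated)
Conditions: LiN(iPr)2 (1.05 equiv), THF, −78 °C; S-ethyl thioacrylate (1.0 equiv), −78 °C; DMPU, −78 to −20 °C; aq NH4Cl; then DBU (0.3 equiv), CH2Cl2, rt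
Reagents that add atoms: S-ethyl thioacrylate, C=CC(=O)SCC
Why: The lactone lithium enolate (C8) adds in a Michael reaction to the β-carbon of the thioacrylate (C14), and the thioester enolate so formed (C13) then displaces the primary iodide at C12, so that both bonds arise in one flask by a Michael-initiated ring closure (Michael addition followed by intramolecular enolate alkylation), the closest known reaction type. The first bond is intermolecular and closes no ring; ring C is closed in the 6-exo-tet mode. C8 is set kinetically by approach of the acceptor anti to the C9 side chain (trans ring fusion) and has no lasting consequence because it is planarised again in step 13. C13 is set under thermodynamic control: DBU equilibrates the thioester α-position to the equatorial site of the trans-fused chair, which is trans to the equatorial spiro carbon C10 across ring C and is the relationship that later lets C16 reach C8 on the face of H-9. The step needs conjugate addition and C-alkylation to beat 1,2-attack, oligomerisation of the acceptor and self-alkylation of the first enolate (four-membered ring or O-alkylation); the more nucleophilic lactone enolate meeting one equivalent of acceptor at −78 °C, and the fast six-membered closure once DMPU is added, should secure this.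

**Step 11**
Reactants: 18 bicyclic thioester lactone
Product: 19 methyl ketone
Conditions: Me2CuLi (from MeLi and CuI), Et2O, −78 °C; aq NH4Cl
Reagents that add atoms: lithium dimethylcuprate, [Li+].C[Cu-]C
Why: Thioesters are converted to ketones by lithium dialkylcuprates without over-addition (cuprate acyl substitution), and the lactone is inert to the cuprate.

**Step 12**
Reactants: 19 methyl ketone
Product: 20 isopropenyl lactone
Conditions: Ph3PCH3Br, KOtBu, THF, 0 °C to rt
Reagents that add atoms: methyltriphenylphosphonium bromide, C[P+](c1ccccc1)(c1ccccc1)c1ccccc1.[Br-]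
Why: Wittig methylenation converts the ketone into the 1,1-disubstituted alkene needed for ring D; any base-induced equilibration at C13 before olefination favours the equatorial configuration already present.

**Step 13**
Reactants: 20 isopropenyl lactone
Product: 22 tetracyclic lactone with exocyclic C16=C17, via silyl ketene acetal 21 (not isolated)
Conditions: LiN(iPr)2, TBSCl, DMPU, THF, −78 to 0 °C; then Pd(OAc)2 (1.0 equiv), AcOH (0.5 equiv), DMSO, 45 °C
Reagents that add atoms: tert-butyldimethylsilyl chloride, CC(C)(C)[Si](C)(C)Cl (retained in 21 only)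
Why: Palladium diacetate-mediated oxidative cyclisation of the silyl ketene acetal onto the alkene (Saegusa–Ito-type cycloalkenylation) joins C8 to the terminal alkene carbon (C15) and β-hydride elimination toward the methyl group gives the exocyclic C16=C17 bond; the tethered alkene can reach planar C8 only on the face cis to H-9, which sets the quaternary C8.

**Step 14**
Reactants: 22 tetracyclic lactone
Product: 23 15-epi allylic alcohol (hydroxyl on the C14 side)
Conditions: SeO2 (0.5 equiv), t-BuOOH, CH2Cl2, 0 °C to rt
Reagents that add atoms: tert-butyl hydroperoxide, CC(C)(C)OO (terminal oxidant; the oxygen is passed on through selenium dioxide, O=[Se]=O)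
Why: Selenium dioxide allylic oxidation (ene reaction, then [2,3]-sigmatropic shift) can only functionalise C15, because C13 is a bridgehead, and should deliver oxygen on the exposed exo face; the ring A alkene is shielded by the adjacent gem-dimethyl carbon.

**Step 15**
Reactants: 23 15-epi allylic alcohol
Product: 24 enone (15-oxo, 16-methylene)
Conditions: Dess–Martin periodinane, NaHCO3, CH2Cl2, rt
Reagents that add atoms: none
Why: Dess–Martin oxidation converts the allylic alcohol (and converges any over-oxidised material) to the conjugated enone so that C15 can be reset by reduction.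

**Step 16**
Reactants: 24 enone
Product: 25 15-alcohol (hydroxyl on the ring C side)
Conditions: NaBH4, CeCl3·7H2O, MeOH, −78 °C
Reagents that add atoms: none
Why: Luche 1,2-reduction delivers hydride to the C15 carbonyl from the exo face (the side of the one-carbon bridge C14), the other face being screened by ring C, so the hydroxyl ends on the ring C side as in the target.

**Step 17**
Reactants: 25 15-alcohol
Product: 26 15-acetate
Conditions: Ac2O, DMAP, pyridine, CH2Cl2, rt
Reagents that add atoms: acetic anhydride, CC(=O)OC(C)=O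
Why: DMAP-catalysed acylation esterifies the only free hydroxyl with retention at C15.

**Step 18**
Reactants: 26 15-acetate
Product: 27 diol acetate (C1–OH, C6–OH)
Conditions: HF·pyridine, pyridine, THF, 0 °C to rt
Reagents that add atoms: none
Why: Buffered fluoride desilylation removes both silyl ethers while the acetate, the lactone and the alkenes are left untouched.

**Step 19**
Reactants: 27 diol acetate
Product: 28 CNP0108627.4
Conditions: Dess–Martin periodinane, NaHCO3, CH2Cl2, 0 °C to rt
Reagents that add atoms: none
Why: Dess–Martin oxidation takes the allylic C1 alcohol to the enone and the primary C6 alcohol to the aldehyde in one operation, the buffered non-basic conditions avoiding epimerisation at C5.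

**Compound list**

1 | 4,4-dimethylcyclohexa-2,5-dien-1-one | CC1(C)C=CC(=O)C=C1 | starting material
2 | (5R)-5-ethenyl-4,4-dimethylcyclohex-2-en-1-one | O=C1C=CC(C)(C)[C@@H](C=C)C1 | intermediate
3 | (5S)-6-[(benzyloxy)methyl]-5-ethenyl-4,4-dimethylcyclohex-2-en-1-one, 5,6-trans | O=C1C=CC(C)(C)[C@@H](C=C)[C@@H]1COCc1ccccc1 | intermediate
4 | methyl 3-[1-[(benzyloxy)methyl]-6-ethenyl-5,5-dimethyl-2-oxocyclohex-3-en-1-yl]propanoate, propanoate chain trans to ethenyl | O=C1C=CC(C)(C)[C@@H](C=C)[C@]1(COCc1ccccc1)CCC(=O)OC | intermediate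
5 | methyl 3-[6-ethenyl-1-(hydroxymethyl)-5,5-dimethyl-2-oxocyclohex-3-en-1-yl]propanoate, configuration as 4 | O=C1C=CC(C)(C)[C@@H](C=C)[C@]1(CO)CCC(=O)OC | intermediate (not isolated)
6 | 11-ethenyl-10,10-dimethyl-2-oxaspiro[5.5]undec-8-ene-3,7-dione, C9 trans and C20 cis to the ethenyl group | O=C1CC[C@]2(CO1)C(=O)C=CC(C)(C)[C@H]2C=C | intermediate
7 | ozonide (1,2,4-trioxolane) of 6 at the former ethenyl group | O=C1CC[C@]2(CO1)C(=O)C=CC(C)(C)[C@H]2C1OCOO1 | intermediate (not isolated)
8 | 7-hydroxy-11-(hydroxymethyl)-10,10-dimethyl-2-oxaspiro[5.5]undec-8-en-3-one, C1–OH cis to C20 and C6 | O=C1CC[C@]2(CO1)[C@@H](O)C=CC(C)(C)[C@H]2CO | intermediate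
9 | bis(tert-butyldimethylsilyl) ether of 8 | O=C1CC[C@]2(CO1)[C@@H](O[Si](C)(C)C(C)(C)C)C=CC(C)(C)[C@H]2CO[Si](C)(C)C(C)(C)C | intermediate
10 | C8 phenylselanyl derivative of 9 (C8 epimers) | O=C1C([Se]c3ccccc3)C[C@]2(CO1)[C@@H](O[Si](C)(C)C(C)(C)C)C=CC(C)(C)[C@H]2CO[Si](C)(C)C(C)(C)C | intermediate (not isolated)
11 | selenoxide of 10 | O=C1C([Se](=O)c3ccccc3)C[C@]2(CO1)[C@@H](O[Si](C)(C)C(C)(C)C)C=CC(C)(C)[C@H]2CO[Si](C)(C)C(C)(C)C | intermediate (not isolated)
12 | α,β-unsaturated spirolactone (C8=C9) | O=C1C=C[C@]2(CO1)[C@@H](O[Si](C)(C)C(C)(C)C)C=CC(C)(C)[C@H]2CO[Si](C)(C)C(C)(C)C | intermediate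
13 | trimethylsilyl ketene acetal of 14 | C[Si](C)(C)OC1=C[C@@H](C=C)[C@]2(CO1)[C@@H](O[Si](C)(C)C(C)(C)C)C=CC(C)(C)[C@H]2CO[Si](C)(C)C(C)(C)C | intermediate (not isolated)
14 | 9-ethenyl spirolactone, ethenyl on the C1 side of the lactone and anti to C5 | O=C1C[C@@H](C=C)[C@]2(CO1)[C@@H](O[Si](C)(C)C(C)(C)C)C=CC(C)(C)[C@H]2CO[Si](C)(C)C(C)(C)C | intermediate
15 | alkylzirconocene chloride, zirconium on C12 | O=C1C[C@@H](CC[Zr](Cl)(C3C=CC=C3)C3C=CC=C3)[C@]2(CO1)[C@@H](O[Si](C)(C)C(C)(C)C)C=CC(C)(C)[C@H]2CO[Si](C)(C)C(C)(C)C | intermediate (not isolated)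
16 | 9-(2-iodoethyl) spirolactone | O=C1C[C@@H](CCI)[C@]2(CO1)[C@@H](O[Si](C)(C)C(C)(C)C)C=CC(C)(C)[C@H]2CO[Si](C)(C)C(C)(C)C | intermediate
17 | lithium thioester enolate of the Michael adduct (C8–C14 formed, C14 trans to the C9 arm) | [Li+].CCSC([O-])=CC[C@H]1C(=O)OC[C@@]2([C@@H]1CCI)[C@@H](O[Si](C)(C)C(C)(C)C)C=CC(C)(C)[C@H]2CO[Si](C)(C)C(C)(C)C | intermediate (not isolated)
18 | trans-fused lactone/cyclohexane with the C13 S-ethyl thioester equatorial, trans to C10 | CCSC(=O)[C@@H]1CC[C@@H]2[C@@H](C1)C(=O)OC[C@]23[C@@H](O[Si](C)(C)C(C)(C)C)C=CC(C)(C)[C@H]3CO[Si](C)(C)C(C)(C)C | intermediate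
19 | C13 methyl ketone, configuration as 18 | CC(=O)[C@@H]1CC[C@@H]2[C@@H](C1)C(=O)OC[C@]23[C@@H](O[Si](C)(C)C(C)(C)C)C=CC(C)(C)[C@H]3CO[Si](C)(C)C(C)(C)C | intermediate
20 | C13 isopropenyl lactone, configuration as 18 | CC(=C)[C@@H]1CC[C@@H]2[C@@H](C1)C(=O)OC[C@]23[C@@H](O[Si](C)(C)C(C)(C)C)C=CC(C)(C)[C@H]3CO[Si](C)(C)C(C)(C)C | intermediate
21 | tert-butyldimethylsilyl ketene acetal of 20 | CC(=C)[C@@H]1CC[C@@H]2C(C1)=C(O[Si](C)(C)C(C)(C)C)OC[C@]23[C@@H](O[Si](C)(C)C(C)(C)C)C=CC(C)(C)[C@H]3CO[Si](C)(C)C(C)(C)C | intermediate (not isolated)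
22 | tetracyclic spirolactone with the bicyclo[3.2.1]octane, C15 methylene and exocyclic C16=C17; C8, C9, C10, C13 as in the target | C=C1[C@@H]2CC[C@@H]3[C@](C2)(C(=O)OC[C@]34[C@@H](O[Si](C)(C)C(C)(C)C)C=CC(C)(C)[C@H]4CO[Si](C)(C)C(C)(C)C)C1 | intermediate
23 | 15-epi alcohol of 25 (hydroxyl on the C14 side) | C=C1[C@@H]2CC[C@@H]3[C@](C2)(C(=O)OC[C@]34[C@@H](O[Si](C)(C)C(C)(C)C)C=CC(C)(C)[C@H]4CO[Si](C)(C)C(C)(C)C)[C@H]1O | intermediate
24 | 15-oxo-16-methylene enone | C=C1[C@@H]2CC[C@@H]3[C@](C2)(C(=O)OC[C@]34[C@@H](O[Si](C)(C)C(C)(C)C)C=CC(C)(C)[C@H]4CO[Si](C)(C)C(C)(C)C)C1=O | intermediate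
25 | 15-alcohol with the target configuration (hydroxyl on the ring C side) | C=C1[C@@H]2CC[C@@H]3[C@](C2)(C(=O)OC[C@]34[C@@H](O[Si](C)(C)C(C)(C)C)C=CC(C)(C)[C@H]4CO[Si](C)(C)C(C)(C)C)[C@@H]1O | intermediate
26 | 15-acetate of 25 | C=C1[C@@H]2CC[C@@H]3[C@](C2)(C(=O)OC[C@]34[C@@H](O[Si](C)(C)C(C)(C)C)C=CC(C)(C)[C@H]4CO[Si](C)(C)C(C)(C)C)[C@@H]1OC(C)=O | intermediate
27 | 15-acetoxy 1,6-diol | C=C1[C@@H]2CC[C@@H]3[C@](C2)(C(=O)OC[C@]34[C@@H](O)C=CC(C)(C)[C@H]4CO)[C@@H]1OC(C)=O | intermediate
28 | CNP0108627.4 | C=C1[C@@H]2CC[C@@H]3[C@](C2)(C(=O)OC[C@]32C(=O)C=CC(C)(C)[C@H]2C=O)[C@@H]1OC(C)=O | target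

**Total step count:** 19 steps. **Longest linear sequence:** 19 steps (fully linear from 1).

**Steps most likely to fail**

1. Step 10 (key step). What may go wrong: anionic oligomerisation of the thioacrylate, acyl transfer (1,2-attack) to the lactone enolate, or cyclisation of the lactone enolate onto its own iodide before the acceptor is captured. Fallback: the two bonds are made separately. Setting out from 14, LiN(iPr)2 and S-ethyl thioacrylate at −78 °C (acetic acid quench) should give the open-chain Michael adduct F1, in which no halide is present. Hydroboration of the ethenyl group with 9-BBN and oxidation with NaBO3·4H2O should give the primary alcohol F2, and I2, PPh3 and imidazole should give the iodo thioester F3. LiN(SiMe3)2 (−78 to −20 °C) deprotonates the more acidic thioester α-position in preference to the lactone and closes ring C; DBU equilibration then brings the material back to the route at 18.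

2. Step 8. What may go wrong: delivery of the ethenyl group to the wrong face of the unsaturated lactone (poor discrimination between the C1 and C5 sides), or sluggish addition at the neopentyl β-carbon. Fallback: catalyst control in place of substrate control. Setting out from 12, a rhodium-catalysed asymmetric conjugate addition of potassium vinyltrifluoroborate ([Rh(cod)2]BF4, the BINAP enantiomer matched to the C1 face, dioxane/H2O, 90 °C; Hayashi–Miyaura reaction) should give the same lactone and returns to the route at 14. This fallback makes no new compound (F0).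

3. Step 13. What may go wrong: protodesilylation of the ketene acetal before the C–C bond forms, β-hydride elimination toward C15 instead of C17, or failure of the strained bridged ring to close. Fallback: ring D is closed by acylation instead, which also delivers the enone directly. Setting out from 19, KN(SiMe3)2 and PhNTf2 (−78 °C) should give the vinyl triflate F4 by kinetic enolisation at the methyl group. Pd(OAc)2, dppp, CO, MeOH and Et3N (DMF, 60 °C) should give the methyl acrylate ester F5. LiN(SiMe3)2 at −78 °C then forms the lactone enolate, which attacks the ester carbonyl in a 5-exo-trig intramolecular Claisen (Dieckmann-type) acylation and returns to the route at enone 24, bypassing 20 to 23.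

**Further compounds**

F1 | step 10 | open-chain Michael adduct of 14 (S-ethyl 3-thiopropanoate arm on C8, trans to the C9 ethenyl group) | CCSC(=O)CC[C@H]1C(=O)OC[C@@]2([C@@H]1C=C)[C@@H](O[Si](C)(C)C(C)(C)C)C=CC(C)(C)[C@H]2CO[Si](C)(C)C(C)(C)C
F2 | step 10 | primary alcohol (C12–OH) from F1 | CCSC(=O)CC[C@H]1C(=O)OC[C@@]2([C@@H]1CCO)[C@@H](O[Si](C)(C)C(C)(C)C)C=CC(C)(C)[C@H]2CO[Si](C)(C)C(C)(C)C
F3 | step 10 | iodo thioester (C12–I) from F2 | CCSC(=O)CC[C@H]1C(=O)OC[C@@]2([C@@H]1CCI)[C@@H](O[Si](C)(C)C(C)(C)C)C=CC(C)(C)[C@H]2CO[Si](C)(C)C(C)(C)C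
F0 | step 8 | none | none
F4 | step 13 | vinyl triflate from methyl ketone 19 | C=C(OS(=O)(=O)C(F)(F)F)[C@@H]1CC[C@@H]2[C@@H](C1)C(=O)OC[C@]23[C@@H](O[Si](C)(C)C(C)(C)C)C=CC(C)(C)[C@H]3CO[Si](C)(C)C(C)(C)C
F5 | step 13 | methyl 2-substituted acrylate (C15 ester on C16) | C=C(C(=O)OC)[C@@H]1CC[C@@H]2[C@@H](C1)C(=O)OC[C@]23[C@@H](O[Si](C)(C)C(C)(C)C)C=CC(C)(C)[C@H]3CO[Si](C)(C)C(C)(C)C
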